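The pyranone ring C of the flavanone is disconnected at the two bonds it shares with ring A, O1–C8a and C4–C4a. A fully benzylated biaryl (S)-β-hydroxy Weinreb amide, which already holds the luteolin unit, catechol ring B, C2 with its oxygen, C3 and C4, is converted into its alkoxide and annulated with 3,5-bis(benzyloxy)benzyne. The oxygen adds to the aryne and the aryl carbanion so formed closes ring C by attacking the amide carbon. The step exploits the ortho placement of O1 and the C4 acyl carbon on ring A, with the C5 oxygen beside C4a steering the aryne regiochemistry. C2 is set earlier by asymmetric transfer hydrogenation, the biaryl bond by Suzuki coupling.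

Key step: step 11

Remark: the biaryl axis between C5' of the flavanone ring B and C6 of the flavone carries no stereodescriptor in the target; it is treated as not configurationally defined and no control of axial chirality is attempted.

Step 1
Reactants: 1 luteolin
Product: 2 7,3',4'-tri-O-benzylluteolin (5-OH free)
Conditions: BnBr (3.3 equiv), K2CO3, DMF, rt
Reagents that add atoms: benzyl bromide BrCc1ccccc1
Why: Williamson etherification should alkylate the 7-, 3'- and 4'-phenols, while the 5-OH, hydrogen-bonded to the C4 carbonyl, is expected to stay free under these mild carbonate conditions.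

Step 2
Reactants: 2 7,3',4'-tri-O-benzylluteolin
Product: 3 7,3',4'-tri-O-benzyl-6-iodoluteolin
Conditions: BnMe3N·ICl2, CaCO3, CH2Cl2/MeOH, rt
Reagents that add atoms: benzyltrimethylammonium dichloroiodate C[N+](C)(C)Cc1ccccc1.Cl[I-]Cl
Why: Electrophilic aromatic iodination ortho to the free, chelated 5-OH; this reagent is known to iodinate 5-hydroxy-7-alkoxyflavones at C6 and not at C8.

Step 3
Reactants: 3 7,3',4'-tri-O-benzyl-6-iodoluteolin
Product: 4 5,7,3',4'-tetra-O-benzyl-6-iodoluteolin
Conditions: BnBr, K2CO3, KI (cat.), DMF, 70 °C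
Reagents that add atoms: benzyl bromide BrCc1ccccc1
Why: Williamson etherification under more forcing conditions should cap the hindered chelated 5-OH, so that no acidic proton remains for the cross-coupling and the later alkoxide/aryne step.

Step 4
Reactants: 5 methyl 3-bromo-4,5-dihydroxybenzoate
Product: 6 methyl 3,4-bis(benzyloxy)-5-bromobenzoate
Conditions: BnBr (2.4 equiv), K2CO3, DMF, rt
Reagents that add atoms: benzyl bromide BrCc1ccccc1
Why: Williamson etherification of both catechol hydroxyls; the methyl ester and aryl bromide are inert to carbonate at room temperature.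

Step 5
Reactants: 6 methyl 3,4-bis(benzyloxy)-5-bromobenzoate; 7 N-methoxy-N-methylacetamide
Product: 9 3-[3,4-bis(benzyloxy)-5-bromophenyl]-N-methoxy-N-methyl-3-oxopropanamide, via lithium amide enolate 8 (not isolated)
Conditions: 7 (2.2 equiv), LiN(i-Pr)2 (2.2 equiv), THF, −78 °C; then 6, −78 to −20 °C; AcOH quench
Reagents that add atoms: none
Why: Crossed Claisen condensation of the preformed lithium enolate with the methyl ester; the second equivalent of enolate deprotonates the β-keto amide as it forms, which should prevent over-addition, and no free amide base is left to attack the aryl bromide.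

Step 6
Reactants: 9 3-[3,4-bis(benzyloxy)-5-bromophenyl]-N-methoxy-N-methyl-3-oxopropanamide
Product: 10 (3S)-3-[3,4-bis(benzyloxy)-5-bromophenyl]-3-hydroxy-N-methoxy-N-methylpropanamide
Conditions: RuCl[(S,S)-TsDPEN](p-cymene) (1 mol%), HCO2H/Et3N (5:2), DMF, 30 °C
Reagents that add atoms: none
Why: Noyori asymmetric transfer hydrogenation: the (S,S)-TsDPEN ruthenium hydride should reduce the aryl ketone on the face that places the aryl group beside the η6-arene (CH/π contact), the same sense that gives (S)-1-arylethanols, so the (S)-benzylic carbinol is expected; the amide carbonyl is not reduced.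

Step 7
Reactants: 10 (3S)-3-[3,4-bis(benzyloxy)-5-bromophenyl]-3-hydroxy-N-methoxy-N-methylpropanamide
Product: 11 (3S)-3-[3,4-bis(benzyloxy)-5-(pinacolatoboryl)phenyl]-3-hydroxy-N-methoxy-N-methylpropanamide
Conditions: B2pin2, PdCl2(dppf) (3 mol%), KOAc, 1,4-dioxane, 85 °C
Reagents that add atoms: bis(pinacolato)diboron CC1(C)OB(OC1(C)C)B1OC(C)(C)C(C)(C)O1
Why: Miyaura borylation of the aryl bromide; the weak acetate base should leave the free carbinol, the Weinreb amide and the stereocentre untouched.

Step 8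
Reactants: 4 5,7,3',4'-tetra-O-benzyl-6-iodoluteolin; 11 (3S)-3-[3,4-bis(benzyloxy)-5-(pinacolatoboryl)phenyl]-3-hydroxy-N-methoxy-N-methylpropanamide
Product: 12 biaryl (3S)-β-hydroxy Weinreb amide (hexabenzylated flavone C6 joined to C5 of the carbinol aryl ring)
Conditions: Pd(OAc)2 (5 mol%), SPhos (10 mol%), K3PO4, toluene/H2O, 80 °C
Reagents that add atoms: none
Why: Suzuki–Miyaura coupling with a bulky biaryl phosphine on zerovalent palladium, a system made for tri-ortho-substituted biaryls; boron sits on the ring with only one ortho oxygen to limit protodeboronation, and the phosphate base should not touch the carbinol centre.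

Step 9
Reactants: 13 3,5-bis(benzyloxy)phenol
Product: 14 3,5-bis(benzyloxy)-2-bromophenol
Conditions: NBS (1.0 equiv), i-Pr2NH (10 mol%), CH2Cl2, −78 to 0 °C
Reagents that add atoms: N-bromosuccinimide O=C1CCC(=O)N1Br
Why: Amine-catalysed ortho-bromination of a phenol: the hydrogen-bonded N-bromoamine should deliver bromine next to the OH, and the two ortho positions are equivalent by symmetry, so the crowded para position between the two benzyloxy groups is avoided.

Step 10
Reactants: 14 3,5-bis(benzyloxy)-2-bromophenol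
Product: 17 3,5-bis(benzyloxy)-2-(trimethylsilyl)phenyl triflate, via aryl trimethylsilyl ether 15 (not isolated), via lithium 2-silylphenoxide 16 (not isolated)
Conditions: (Me3Si)2NH, THF, 65 °C, then evaporation; n-BuLi, THF, −78 °C; Tf2O, −78 °C to rt
Reagents that add atoms: hexamethyldisilazane C[Si](C)(C)N[Si](C)(C)C; trifluoromethanesulfonic anhydride O=S(=O)(OS(=O)(=O)C(F)(F)F)C(F)(F)F
Why: O-silylation, bromine–lithium exchange and retro-Brook 1,3-shift of silicon from oxygen to carbon, then triflation of the lithium phenoxide, is the standard one-flask route to 2-silylaryl triflates.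

Step 11
Reactants: 12 biaryl (3S)-β-hydroxy Weinreb amide; 17 3,5-bis(benzyloxy)-2-(trimethylsilyl)phenyl triflate
Product: 21 octabenzylated (2S)-flavanone–flavone, via sodium alkoxide 18 (not isolated), via aryne 19 (not isolated), via hemiaminal alkoxide 20 (not isolated)
Conditions: NaH (1.05 equiv), THF, 0 °C; then 17 (1.5 equiv, slow addition), KF, 18-crown-6, 0 °C to rt; AcOH, 0 °C
Reagents that add atoms: none
Why: Proposed new method: fluoride-induced 1,2-elimination of 17 gives aryne 19, the alkoxide oxygen of 18 adds to its C1, and the resulting C2 aryl carbanion attacks the tethered Weinreb amide carbonyl to give hemiaminal alkoxide 20, which releases the ketone only on acidic quench. The closest known reaction type is the fluoride-mediated annulation of arynes with salicylate esters to xanthones (O-arylation followed by intramolecular acyl capture), and more broadly aryne σ-insertion; its extension to an aliphatic β-alkoxy amide is the untested element. Ring C is closed by a 6-exo-trig attack of the aryl carbanion (future C4a) on the amide carbon (future C4). No new stereocentre appears in the product: C2 is carried over from 12 with its C–O bond intact, and the transient hemiaminal centre at C4 is destroyed on quench. The step needs regioselective addition to the unsymmetrical aryne, which the 3-benzyloxy group should secure by directing the nucleophile to the distal aryne carbon (inductive stabilisation of the carbanion ortho to oxygen, aryne distortion), so that the acyl carbon ends up beside the C5 oxygen. It also needs carbonyl addition to outrun proton transfer and the product to be shielded from base-induced retro-oxa-Michael opening; the pre-formed alkoxide (no OH proton) and the persistence of 20 until quench are relied on for this.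

Step 12
Reactants: 21 octabenzylated (2S)-flavanone–flavone
Product: 22 target, (2S)-2-{3,4-dihydroxy-5-[5,7-dihydroxy-2-(3,4-dihydroxyphenyl)-4-oxo-4H-chromen-6-yl]phenyl}-5,7-dihydroxychroman-4-one
Conditions: H2 (1 atm), 10% Pd/C, THF/MeOH, rt
Reagents that add atoms: none
Why: Catalytic hydrogenolysis of the eight aryl benzyl ethers under neutral conditions should not epimerise C2, and the flavone C2=C3 bond and the flavanone C2–O1 bond are normally inert at ambient pressure.

Compound list
1 | luteolin, 2-(3,4-dihydroxyphenyl)-5,7-dihydroxy-4H-chromen-4-one | O=c1cc(-c2ccc(O)c(O)c2)oc2cc(O)cc(O)c12 | starting material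
2 | 7-(benzyloxy)-2-[3,4-bis(benzyloxy)phenyl]-5-hydroxy-4H-chromen-4-one | O=c1cc(-c2ccc(OCc3ccccc3)c(OCc3ccccc3)c2)oc2cc(OCc3ccccc3)cc(O)c12 | intermediate
3 | 7-(benzyloxy)-2-[3,4-bis(benzyloxy)phenyl]-5-hydroxy-6-iodo-4H-chromen-4-one | O=c1cc(-c2ccc(OCc3ccccc3)c(OCc3ccccc3)c2)oc2cc(OCc3ccccc3)c(I)c(O)c12 | intermediate
4 | 5,7-bis(benzyloxy)-2-[3,4-bis(benzyloxy)phenyl]-6-iodo-4H-chromen-4-one | O=c1cc(-c2ccc(OCc3ccccc3)c(OCc3ccccc3)c2)oc2cc(OCc3ccccc3)c(I)c(OCc3ccccc3)c12 | intermediate
5 | methyl 3-bromo-4,5-dihydroxybenzoate | COC(=O)c1cc(O)c(O)c(Br)c1 | starting material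
6 | methyl 3,4-bis(benzyloxy)-5-bromobenzoate | COC(=O)c1cc(OCc2ccccc2)c(OCc2ccccc2)c(Br)c1 | intermediate
7 | N-methoxy-N-methylacetamide | CC(=O)N(C)OC | starting material
8 | lithium 1-[methoxy(methyl)amino]ethen-1-olate (lithium enolate of 7, formed in the flask) | [Li+].[O-]C(=C)N(C)OC | intermediate
9 | 3-[3,4-bis(benzyloxy)-5-bromophenyl]-N-methoxy-N-methyl-3-oxopropanamide | CON(C)C(=O)CC(=O)c1cc(OCc2ccccc2)c(OCc2ccccc2)c(Br)c1 | intermediate
10 | (3S)-3-[3,4-bis(benzyloxy)-5-bromophenyl]-3-hydroxy-N-methoxy-N-methylpropanamide | CON(C)C(=O)C[C@@H](c1cc(OCc2ccccc2)c(OCc2ccccc2)c(Br)c1)O | intermediate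
11 | (3S)-3-[3,4-bis(benzyloxy)-5-(4,4,5,5-tetramethyl-1,3,2-dioxaborolan-2-yl)phenyl]-3-hydroxy-N-methoxy-N-methylpropanamide | CON(C)C(=O)C[C@@H](c1cc(OCc2ccccc2)c(OCc2ccccc2)c(B2OC(C)(C)C(C)(C)O2)c1)O | intermediate
12 | (3S)-3-{3,4-bis(benzyloxy)-5-[5,7-bis(benzyloxy)-2-(3,4-bis(benzyloxy)phenyl)-4-oxo-4H-chromen-6-yl]phenyl}-3-hydroxy-N-methoxy-N-methylpropanamide | CON(C)C(=O)C[C@@H](c1cc(OCc2ccccc2)c(OCc2ccccc2)c(-c2c(OCc3ccccc3)cc3oc(-c4ccc(OCc5ccccc5)c(OCc5ccccc5)c4)cc(=O)c3c2OCc2ccccc2)c1)O | intermediate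
13 | 3,5-bis(benzyloxy)phenol | Oc1cc(OCc2ccccc2)cc(OCc2ccccc2)c1 | starting material
14 | 3,5-bis(benzyloxy)-2-bromophenol | Oc1cc(OCc2ccccc2)cc(OCc2ccccc2)c1Br | intermediate
15 | [3,5-bis(benzyloxy)-2-bromophenoxy]trimethylsilane (formed in the flask) | C[Si](C)(C)Oc1cc(OCc2ccccc2)cc(OCc2ccccc2)c1Br | intermediate
16 | lithium 3,5-bis(benzyloxy)-2-(trimethylsilyl)phenolate (formed in the flask) | [Li+].[O-]c1cc(OCc2ccccc2)cc(OCc2ccccc2)c1[Si](C)(C)C | intermediate
17 | 3,5-bis(benzyloxy)-2-(trimethylsilyl)phenyl trifluoromethanesulfonate | C[Si](C)(C)c1c(OS(=O)(=O)C(F)(F)F)cc(OCc2ccccc2)cc1OCc1ccccc1 | intermediate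
18 | sodium alkoxide of 12 (formed in the flask) | [Na+].CON(C)C(=O)C[C@@H](c1cc(OCc2ccccc2)c(OCc2ccccc2)c(-c2c(OCc3ccccc3)cc3oc(-c4ccc(OCc5ccccc5)c(OCc5ccccc5)c4)cc(=O)c3c2OCc2ccccc2)c1)[O-] | intermediate
19 | 3,5-bis(benzyloxy)benzyne, 1,2-didehydro-3,5-bis(benzyloxy)benzene (formed in the flask) | C1#CC(OCc2ccccc2)=CC(OCc2ccccc2)=C1 | intermediate
20 | sodium (2S)-5,7-bis(benzyloxy)-2-{3,4-bis(benzyloxy)-5-[5,7-bis(benzyloxy)-2-(3,4-bis(benzyloxy)phenyl)-4-oxo-4H-chromen-6-yl]phenyl}-4-[methoxy(methyl)amino]chroman-4-olate (formed in the flask, C4 configuration undefined) | [Na+].CON(C)C1([O-])C[C@@H](c2cc(OCc3ccccc3)c(OCc3ccccc3)c(-c3c(OCc4ccccc4)cc4oc(-c5ccc(OCc6ccccc6)c(OCc6ccccc6)c5)cc(=O)c4c3OCc3ccccc3)c2)Oc2cc(OCc3ccccc3)cc(OCc3ccccc3)c21 | intermediate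
21 | (2S)-5,7-bis(benzyloxy)-2-{3,4-bis(benzyloxy)-5-[5,7-bis(benzyloxy)-2-(3,4-bis(benzyloxy)phenyl)-4-oxo-4H-chromen-6-yl]phenyl}chroman-4-one | O=C1C[C@@H](c2cc(OCc3ccccc3)c(OCc3ccccc3)c(-c3c(OCc4ccccc4)cc4oc(-c5ccc(OCc6ccccc6)c(OCc6ccccc6)c5)cc(=O)c4c3OCc3ccccc3)c2)Oc2cc(OCc3ccccc3)cc(OCc3ccccc3)c21 | intermediate
22 | (2S)-2-{3,4-dihydroxy-5-[5,7-dihydroxy-2-(3,4-dihydroxyphenyl)-4-oxo-4H-chromen-6-yl]phenyl}-5,7-dihydroxychroman-4-one | O=C1C[C@@H](c2cc(O)c(O)c(-c3c(O)cc4oc(-c5ccc(O)c(O)c5)cc(=O)c4c3O)c2)Oc2cc(O)cc(O)c21 | target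

Total step count: 12 steps.
Longest linear sequence: 7 steps (5 → 6 → 9 → 10 → 11 → 12 → 21 → 22; steps 4, 5, 6, 7, 8, 11 and 12).

Steps most likely to fail

1. Step 11 (proposed new method). The aryl carbanion may take a proton from the α-CH2 of the amide instead of adding to the carbonyl, which would be followed by β-elimination of the aryloxide. The alkoxide may also fragment by retro-aldol reaction before it meets the aryne, or the hemiaminal adduct may collapse early and expose the flavanone to base, with ring opening and loss of configuration at C2. The fallback closes the same C4–C4a bond by known chemistry and sets out from 12. Dess–Martin oxidation (CH2Cl2, rt) would give the biaryl β-keto Weinreb amide F1. Noyori transfer hydrogenation with RuCl[(R,R)-TsDPEN](p-cymene) in HCO2H/Et3N would give the (R)-carbinol F2. Mitsunobu etherification of F2 with bromophenol 14 (PPh3, DIAD, THF, 0 °C) should proceed with inversion to the (S)-2-bromoaryl ether F3. Bromine–lithium exchange (t-BuLi, THF, −100 °C) and attack of the aryllithium on the Weinreb amide (Parham cyclization), with acidic quench, would return the route to 21.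

2. Step 8. Transmetalation at the doubly ortho-oxygenated aryl–palladium centre may be slow, so that protodeboronation of 11 or reductive deiodination of 4 takes over. The fallback changes the nucleophile and removes base and water; it sets out from 10. Stannylation (Me3SnSnMe3, Pd(PPh3)4, toluene, 100 °C) would give the arylstannane F4, and Stille coupling of F4 with iodide 4 (Pd(PPh3)4, CuI, CsF, DMF, 45 °C) would return to 12.

3. Step 12. Hydrogenolysis may stall at the hindered benzyl ethers, or it may over-reduce: saturation of the flavone C2=C3 bond or reductive opening of the benzylic C2–O1 bond of the flavanone. The fallback replaces hydrogenolysis by Lewis-acid debenzylation with a cation scavenger (BCl3, pentamethylbenzene, CH2Cl2, −78 °C, then MeOH quench). It sets out from 21 and arrives directly at 22 without any new intermediate.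

Further compounds
F1 | step 11 | 3-{3,4-bis(benzyloxy)-5-[5,7-bis(benzyloxy)-2-(3,4-bis(benzyloxy)phenyl)-4-oxo-4H-chromen-6-yl]phenyl}-N-methoxy-N-methyl-3-oxopropanamide | CON(C)C(=O)CC(=O)c1cc(OCc2ccccc2)c(OCc2ccccc2)c(-c2c(OCc3ccccc3)cc3oc(-c4ccc(OCc5ccccc5)c(OCc5ccccc5)c4)cc(=O)c3c2OCc2ccccc2)c1
F2 | step 11 | (3R)-3-{3,4-bis(benzyloxy)-5-[5,7-bis(benzyloxy)-2-(3,4-bis(benzyloxy)phenyl)-4-oxo-4H-chromen-6-yl]phenyl}-3-hydroxy-N-methoxy-N-methylpropanamide | CON(C)C(=O)C[C@H](c1cc(OCc2ccccc2)c(OCc2ccccc2)c(-c2c(OCc3ccccc3)cc3oc(-c4ccc(OCc5ccccc5)c(OCc5ccccc5)c4)cc(=O)c3c2OCc2ccccc2)c1)O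
F3 | step 11 | (3S)-3-[3,5-bis(benzyloxy)-2-bromophenoxy]-3-{3,4-bis(benzyloxy)-5-[5,7-bis(benzyloxy)-2-(3,4-bis(benzyloxy)phenyl)-4-oxo-4H-chromen-6-yl]phenyl}-N-methoxy-N-methylpropanamide | CON(C)C(=O)C[C@@H](c1cc(OCc2ccccc2)c(OCc2ccccc2)c(-c2c(OCc3ccccc3)cc3oc(-c4ccc(OCc5ccccc5)c(OCc5ccccc5)c4)cc(=O)c3c2OCc2ccccc2)c1)Oc1cc(OCc2ccccc2)cc(OCc2ccccc2)c1Br
F4 | step 8 | (3S)-3-[3,4-bis(benzyloxy)-5-(trimethylstannyl)phenyl]-3-hydroxy-N-methoxy-N-methylpropanamide | CON(C)C(=O)C[C@@H](c1cc(OCc2ccccc2)c(OCc2ccccc2)c([Sn](C)(C)C)c1)O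
F0 | step 12 | none | none
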